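**Strategy.** The route closes the cyclopentane of the bicyclo[3.2.1]octene last, by joining the quaternary carbon that carries methyl and methoxycarbonyl to the bridgehead CH. One cobalt-hydride hydrogen-atom shuttle should do this: H• adds to the CH2 of an α-substituted acrylate (creating the C-methyl), the tertiary α-ester radical closes 5-exo onto a ring alkene, and H• loss from the doubly allylic CH2 installs the diene. It exploits that this quaternary carbon is α to the ester and that the bridgehead CH ends the C=C–C=C–O dienol ether of the dihydropyran. The precursor is the cyclopentane-fused dihydropyran acylal bearing a cyclohexa-1,4-diene and an acrylate side chain.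

Key step: step 9

Remark: lactol 16 is carried as an anomeric mixture; if the diethyl acetal of 10 partly exchanges with methanol in step 4, the mixture converges in step 5.

**Step 1**
Reactants: 1 cyclopentene
Product: 4 5,5-dimethoxypentanal, via methoxy hydroperoxide aldehyde 2 (not isolated), via hydroperoxy dimethyl acetal 3 (not isolated)
Conditions: O3, CH2Cl2/MeOH, −78 °C; TsOH (cat.), rt; NaHCO3, then Me2S, rt
Reagents that add atoms: ozone ([O-][O+]=O); methanol (CO)
Why: Ozonolysis with terminal differentiation: methanol traps the carbonyl oxide as a methoxy hydroperoxide while the other terminus is the aldehyde, acid converts that aldehyde into its dimethyl acetal, and dimethyl sulfide then reduces the peroxide terminus to the free aldehyde; no stereocentre is formed.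

**Step 2**
Reactants: 4 5,5-dimethoxypentanal; 5 Meldrum's acid (2,2-dimethyl-1,3-dioxane-4,6-dione)
Product: 6 5-(5,5-dimethoxypentylidene)-2,2-dimethyl-1,3-dioxane-4,6-dione
Conditions: pyrrolidinium acetate (cat.), 4 Å MS, benzene, rt
Reagents that add atoms: none
Why: Knoevenagel condensation of the strongly C–H acidic Meldrum's acid with the aldehyde under mild ammonium carboxylate catalysis, with sieves removing water so that the acetal survives; no stereocentre is formed.

**Step 3**
Reactants: 6 5-(5,5-dimethoxypentylidene)-2,2-dimethyl-1,3-dioxane-4,6-dione; 7 3,3-diethoxyprop-1-yne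
Product: 8 5-[(4S)-1,1-diethoxy-8,8-dimethoxyoct-2-yn-4-yl]-2,2-dimethyl-1,3-dioxane-4,6-dione
Conditions: Cu(OAc)2·H2O (cat.), PINAP ligand (cat.), sodium ascorbate, H2O/t-BuOH, 0 °C
Reagents that add atoms: none
Why: Copper(I)-catalysed enantioselective conjugate alkynylation of an alkylidene Meldrum's acid: the copper acetylide formed in situ adds to the doubly activated alkene, and the chiral P,N ligand (enantiomer chosen to give the S adduct) differentiates the alkene faces and so sets the propargylic stereocentre.

**Step 4**
Reactants: 8 5-[(4S)-1,1-diethoxy-8,8-dimethoxyoct-2-yn-4-yl]-2,2-dimethyl-1,3-dioxane-4,6-dione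
Product: 10 methyl 2-[(4R)-1,1-diethoxy-8,8-dimethoxyoct-2-yn-4-yl]prop-2-enoate, via Mannich base 9 (not isolated)
Conditions: Eschenmoser's salt, MeOH, 65 °C
Reagents that add atoms: Eschenmoser's salt (C=[N+](C)C.[I-]); methanol (CO)
Why: Mannich methylenation followed by methanolysis of the dioxanedione and decarboxylative loss of dimethylamine converts the monosubstituted Meldrum's acid directly into the α-substituted methyl acrylate; the stereocentre is untouched (its descriptor becomes R only through the change in priorities).

**Step 5**
Reactants: 10 methyl 2-[(4R)-1,1-diethoxy-8,8-dimethoxyoct-2-yn-4-yl]prop-2-enoate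
Product: 11 methyl 2-[(4R)-1,8-dioxooct-2-yn-4-yl]prop-2-enoate
Conditions: HCO2H/H2O (9:1), CH2Cl2, rt
Reagents that add atoms: water (O)
Why: Acid-catalysed acetal hydrolysis unmasks both aldehydes, the formic acid medium being strong enough for the slower propargylic acetal; the stereocentre is not epimerised under acidic conditions.

**Step 6**
Reactants: 11 methyl 2-[(4R)-1,8-dioxooct-2-yn-4-yl]prop-2-enoate; 12 buta-1,3-diene
Product: 13 methyl 2-[(1R)-1-(2-formylcyclohexa-1,4-dien-1-yl)-5-oxopentyl]prop-2-enoate
Conditions: butadiene (excess), BHT (cat.), toluene, 100 °C, sealed tube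
Reagents that add atoms: none
Why: Diels–Alder reaction in which butadiene adds to the alkynal, the most electron-poor and least hindered 2π unit (the α-substituted acrylate and the saturated aldehyde react far more slowly), giving the cyclohexa-1,4-diene with the formyl-bearing alkene retained; no new stereocentre.

**Step 7**
Reactants: 13 methyl 2-[(1R)-1-(2-formylcyclohexa-1,4-dien-1-yl)-5-oxopentyl]prop-2-enoate
Product: 16 tricyclic lactol (anomeric mixture), via enamine 14 (not isolated), via N,O-acetal 15 (not isolated)
Conditions: PhNHMe, 4 Å MS, benzene, rt to 60 °C; then wet silica gel (or dilute aq. TsOH, THF, 0 °C)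
Reagents that add atoms: water (O)
Why: Intramolecular enamine–enal inverse-demand hetero-Diels–Alder reaction (iridoid-type cyclization): N-methylaniline condenses only with the saturated aldehyde, the (E)-enamine adds across the 1-oxadiene to close the cyclopentane and the dihydropyran together, allylic 1,3-strain keeps the C–H of the existing stereocentre in the plane of the formyl-bearing alkene so that the three-atom tether attacks the face that places the acrylate-bearing carbon cis to the diene CH2 (quaternary carbon) with cis ring fusion (ring-fusion CH), and mild hydrolysis of the N,O-acetal releases the lactol.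

**Step 8**
Reactants: 16 tricyclic lactol (anomeric mixture)
Product: 17 tricyclic isovalerate acylal
Conditions: (i-PrCH2CO)2O, Et3N, DMAP (cat.), CH2Cl2, 0 °C
Reagents that add atoms: isovaleric anhydride (CC(C)CC(=O)OC(=O)CC(C)C)
Why: DMAP-catalysed acylation of the lactol: the anomers interconvert through the open form and the less hindered hydroxyl, trans to the cyclopentane CH2 and favoured by the anomeric effect, is esterified, which sets the acetal carbon.

**Step 9**
Reactants: 17 tricyclic isovalerate acylal
Product: 18 CNP0315847.1 (target)
Conditions: Co(dmgBF2)2(H2O)2 (cat.), H2 (3 atm), benzene, 50 °C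
Reagents that add atoms: none
Why: A cobalt(III) hydride formed from the cobaloxime and H2 transfers H• to the acrylate CH2 (as in catalytic chain transfer with methacrylates), which creates the C-methyl group and a tertiary α-ester radical; this radical adds to the near carbon of the ring alkene, and cobalt(II) then takes H• from the doubly allylic CH2, so the catalyst is returned and the conjugated dienol ether results. The closest known reaction type is the cobaloxime/H2 radical cycloisomerization of α-substituted acrylates that carry a tethered alkene. The cyclopentane closes in the 5-exo-trig mode, the radical carbon being held over the alkene by the ring fusion set in step 7. The bridgehead CH is fixed by the tether (the side chain reaches only the alkene face on which it sits); the quaternary carbon is fixed by allylic 1,3-strain in the planar ester-conjugated radical, where the methoxycarbonyl group eclipses the small C–H of the neighbouring stereocentre instead of the cyclopentane CH2, so the ester should end endo over the diene bridge and the new methyl exo. Chemoselective initiation is needed and is secured because the acrylate is the only 1,1-disubstituted, radical-stabilising alkene (the enol ether is fully substituted at its hydrogen-accepting carbon and the ring alkene is 1,2-disubstituted), while 5-exo is geometrically preferred over 6-endo. Termination is regiospecific because the only other β-hydrogen sits on the bridgehead, where an alkene is forbidden, and the hydrogen shuttle has no further isomerisation open to it in the product.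

**Compound list**

1 | cyclopentene | C1=CCCC1 | starting material
2 | 5-hydroperoxy-5-methoxypentanal | COC(OO)CCCC=O | intermediate
3 | 5-hydroperoxy-1,1,5-trimethoxypentane | COC(OO)CCCC(OC)OC | intermediate
4 | 5,5-dimethoxypentanal | COC(OC)CCCC=O | intermediate
5 | Meldrum's acid (2,2-dimethyl-1,3-dioxane-4,6-dione) | CC1(C)OC(=O)CC(=O)O1 | starting material
6 | 5-(5,5-dimethoxypentylidene)-2,2-dimethyl-1,3-dioxane-4,6-dione | COC(OC)CCCC=C1C(=O)OC(C)(C)OC1=O | intermediate
7 | 3,3-diethoxyprop-1-yne | C#CC(OCC)OCC | starting material
8 | 5-[(4S)-1,1-diethoxy-8,8-dimethoxyoct-2-yn-4-yl]-2,2-dimethyl-1,3-dioxane-4,6-dione | COC(OC)CCC[C@@H](C1C(=O)OC(C)(C)OC1=O)C#CC(OCC)OCC | intermediate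
9 | Mannich base: 8 carrying a (dimethylamino)methyl group on C5 of the dioxanedione, same configuration in space | COC(OC)CCC[C@@H](C1(CN(C)C)C(=O)OC(C)(C)OC1=O)C#CC(OCC)OCC | intermediate
10 | methyl 2-[(4R)-1,1-diethoxy-8,8-dimethoxyoct-2-yn-4-yl]prop-2-enoate | COC(OC)CCC[C@@H](C(=C)C(=O)OC)C#CC(OCC)OCC | intermediate
11 | methyl 2-[(4R)-1,8-dioxooct-2-yn-4-yl]prop-2-enoate | O=CCCC[C@@H](C(=C)C(=O)OC)C#CC=O | intermediate
12 | buta-1,3-diene | C=CC=C | starting material
13 | methyl 2-[(1R)-1-(2-formylcyclohexa-1,4-dien-1-yl)-5-oxopentyl]prop-2-enoate | O=CCCC[C@@H](C(=C)C(=O)OC)C1=C(C=O)CC=CC1 | intermediate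
14 | methyl 2-[(1R,4E)-1-(2-formylcyclohexa-1,4-dien-1-yl)-5-[methyl(phenyl)amino]pent-4-en-1-yl]prop-2-enoate | CN(c1ccccc1)/C=C/CC[C@@H](C(=C)C(=O)OC)C1=C(C=O)CC=CC1 | intermediate
15 | N,O-acetal: lactol 16 with N-methylanilino in place of OH at the acetal carbon, trans to the cyclopentane CH2 | C1C=CCC2=CO[C@@H](N(C)c4ccccc4)[C@@H]3CC[C@@H](C(=C)C(=O)OC)[C@]123 | intermediate
16 | tricyclic lactol: cis-fused 1-hydroxy-1,4a,5,6,7,7a-hexahydrocyclopenta[c]pyran (C3=C4 enol ether) whose C4–C4a bond also belongs to a cyclohexa-1,4-diene (C4–CH2–CH=CH–CH2–C4a) and whose C5 carries a 1-(methoxycarbonyl)ethenyl group cis to the diene CH2 on C4a; anomeric mixture | C1C=CCC2=COC(O)[C@@H]3CC[C@@H](C(=C)C(=O)OC)[C@]123 | intermediate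
17 | tricyclic isovalerate acylal: 16 with the C1 oxygen acylated by 3-methylbutanoyl, trans to the C7 methylene (cis to H-7a) | C1C=CCC2=CO[C@@H](OC(=O)CC(C)C)[C@@H]3CC[C@@H](C(=C)C(=O)OC)[C@]123 | intermediate
18 | CNP0315847.1: 17 after bonding of the acrylate α-carbon (now quaternary, methyl exo, CO2Me endo) to the former alkene carbon next to the diene CH2, with the C=C shifted into conjugation with the enol ether | COC(=O)[C@]1(C)[C@@H]2C=CC3=CO[C@@H](OC(=O)CC(C)C)[C@@H]4CC[C@@H]1[C@]34C2 | target

**Total step count:** 9
**Longest linear sequence:** 9 steps (fully linear from cyclopentene)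

**Steps most likely to fail**

1. Step 9. Return of H• from the tertiary radical to cobalt may outrun closure onto the unactivated ring alkene, which would isomerise the acrylate to the tetrasubstituted enoate and erode the adjacent stereocentre; the facial bias at the quaternary carbon may also be incomplete. Fallback (polar instead of radical C–C formation), from 17: RhCl(PPh3)3-catalysed 1,4-hydrosilylation with Et3SiH should give the triethylsilyl ketene acetal F1. Pd(OAc)2 in MeCN should then effect an oxidative cycloalkenylation (attack of the palladium enolate on the ring alkene, β-hydride elimination toward the doubly allylic CH2), which returns to the route at 18.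

2. Step 7. Cycloaddition at the fully substituted β-carbon may be slow, which would leave room for enamine addition to the acrylate or for dienamine formation at the enal with loss of the stereocentre. Fallback (amine-free, enol ester as the 2π partner, acyloxy acetal made in the cycloaddition), from 10: PPTS in wet acetone should cleave only the aliphatic dimethyl acetal to give aldehyde F2. Isovaleric anhydride/KOAc at 120 °C should convert it into the enol isovalerate F3, of which the (E)-isomer is used. Formic acid then unmasks the alkynal F4, and butadiene as in step 6 gives the cyclohexadienyl enal F5. Heating F5 (xylene, 150 °C, Eu(fod)3 if needed) should give the enal/enol-ester hetero-Diels–Alder adduct, which is 17 itself, where the route resumes.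

3. Step 3. Enantiofacial selectivity and turnover may be poor with a non-aryl alkyne and an unbranched alkylidene, and the alkylidene may isomerise out of conjugation. Fallback (stereocentre set by allylic substitution instead of conjugate addition), from 4: Morita–Baylis–Hillman reaction with methyl acrylate (DABCO) should give the allylic alcohol F6, and NBS/Me2S the rearranged (Z)-allylic bromide F7. A copper/chiral NHC-catalysed anti-SN2′ substitution with the diisobutyl(alkynyl)aluminium reagent prepared from 7 (DIBAL-H, Et3N cat.) should then give 10 directly, where the route resumes.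

**Further compounds**

F1 | step 9 | triethylsilyl ketene acetal of the saturated methyl ester derived from 17 | C1C=CCC2=CO[C@@H](OC(=O)CC(C)C)[C@@H]3CC[C@@H](C(C)=C(OC)O[Si](CC)(CC)CC)[C@]123
F2 | step 7 | methyl 2-[(4R)-1,1-diethoxy-8-oxooct-2-yn-4-yl]prop-2-enoate | O=CCCC[C@@H](C(=C)C(=O)OC)C#CC(OCC)OCC
F3 | step 7 | (E)-enol 3-methylbutanoate of F2 | CC(C)CC(=O)O/C=C/CC[C@@H](C(=C)C(=O)OC)C#CC(OCC)OCC
F4 | step 7 | alkynal from F3 (diethyl acetal cleaved) | CC(C)CC(=O)O/C=C/CC[C@@H](C(=C)C(=O)OC)C#CC=O
F5 | step 7 | 2-formylcyclohexa-1,4-dienyl enol ester from F4 and butadiene | CC(C)CC(=O)O/C=C/CC[C@@H](C(=C)C(=O)OC)C1=C(C=O)CC=CC1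
F6 | step 3 | methyl 2-(1-hydroxy-5,5-dimethoxypentyl)prop-2-enoate | COC(OC)CCCC(O)C(=C)C(=O)OC
F7 | step 3 | methyl (2Z)-2-(bromomethyl)-7,7-dimethoxyhept-2-enoate | COC(OC)CCC/C=C(\CBr)C(=O)OC
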